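**Retrosynthetic overview**
1. Both oxolane rings of the spiroketal and the spiro stereocentre are made last, in one step, from an acyclic alkynediol that already carries the phthalide (new gold/confined chiral acid relay cycloisomerisation).
2. The phthalide lactone ring comes from an (R)-configured ortho-bromo benzylic alcohol (Br/Li exchange, CO2, lactonisation); C3 is set by CBS reduction of the aryl ketone.
3. The aryl ketone comes from 2-bromo-3,5-dimethoxybenzaldehyde and the Grignard reagent of a 14-carbon bromo-alkyne bis-silyl ether.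
4. The 14-carbon chain comes from BF3-mediated opening of (R)-2-(6-bromohexyl)oxirane (hydrolytic kinetic resolution) by the acetylide of TBS-protected (R)-hex-5-yn-2-ol, itself made from (R)-propylene oxide.
5. Ring order: benzene ring bought, lactone ring second, the two spiroketal rings together last.

Assumption: which enantiomer of the IDPi acid (N-triflyl imidodiphosphorimidate built from two 3,3'-bis[3,5-bis(trifluoromethyl)phenyl]-BINOL units) gives the (5S) spiro centre must be found by experiment; the (S,S) acid is written and its mirror image is used if the induction is opposite.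

**Route**

Step 1
Reactants: 1 1-(trimethylsilyl)propyne; 2 (R)-propylene oxide
Product: 4 (2R)-6-(trimethylsilyl)hex-5-yn-2-ol, via lithiated propyne 3 (not isolated)
Conditions: n-BuLi, THF, −78 to −20 °C; then 2, BF3·OEt2, −78 °C; H2O
Reagents that add atoms: none
Why: Propargylic lithiation followed by BF3-assisted SN2 epoxide opening at the CH2 terminus leaves the C–O stereocentre of 2 untouched, so 4 is (R), and the silyl cap steers attack through the propargyl rather than the allenyl terminus.

Step 2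
Reactants: 4 (2R)-6-(trimethylsilyl)hex-5-yn-2-ol
Product: 5 tert-butyldimethyl{[(2R)-6-(trimethylsilyl)hex-5-yn-2-yl]oxy}silane
Conditions: TBSCl, imidazole, DMF, rt
Reagents that add atoms: tert-butyldimethylsilyl chloride (TBSCl), CC(C)(C)[Si](C)(C)Cl
Why: Standard silyl ether formation protects the secondary alcohol for the later organolithium and Grignard steps.

Step 3
Reactants: 5 tert-butyldimethyl{[(2R)-6-(trimethylsilyl)hex-5-yn-2-yl]oxy}silane
Product: 6 tert-butyl[(2R)-hex-5-yn-2-yloxy]dimethylsilane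
Conditions: K2CO3 (0.2 equiv), MeOH, rt
Reagents that add atoms: none
Why: Base-catalysed methanolysis (protodesilylation) cleaves only the alkynyl C–Si bond and leaves the O–TBS ether intact.

Step 4
Reactants: 7 8-bromooct-1-ene
Product: 8 rac-2-(6-bromohexyl)oxirane
Conditions: mCPBA, CH2Cl2, 0 °C to rt
Reagents that add atoms: 3-chloroperoxybenzoic acid (mCPBA), O=C(OO)c1cccc(Cl)c1
Why: Prilezhaev epoxidation of the terminal alkene, to which the primary bromide is inert.

Step 5
Reactants: 8 rac-2-(6-bromohexyl)oxirane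
Product: 9 (2R)-2-(6-bromohexyl)oxirane
Conditions: (R,R)-(salen)Co(OAc) (0.5 mol %; salen = N,N'-bis(3,5-di-tert-butylsalicylidene)cyclohexane-1,2-diaminate, trivalent cobalt), H2O (0.55 equiv), THF, 0 °C to rt
Reagents that add atoms: none
Why: Jacobsen hydrolytic kinetic resolution, in which the (R,R) catalyst hydrolyses the (S)-epoxide and leaves the (R)-epoxide in high ee (at most 50% yield), fixing the future C2 of the spiroketal.

Step 6
Reactants: 6 tert-butyl[(2R)-hex-5-yn-2-yloxy]dimethylsilane; 9 (2R)-2-(6-bromohexyl)oxirane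
Product: 11 (7R,13R)-1-bromo-13-[(tert-butyldimethylsilyl)oxy]tetradec-9-yn-7-ol, via lithium acetylide 10 (not isolated)
Conditions: 6, n-BuLi, THF, −78 °C; BF3·OEt2; then 9, −78 °C; H2O
Reagents that add atoms: none
Why: BF3-mediated alkynylation of a terminal epoxide (Yamaguchi-type) opens 9 at CH2, so the carbinol carbon keeps its (R) configuration, and the primary bromide does not react at −78 °C.

Step 7
Reactants: 11 (7R,13R)-1-bromo-13-[(tert-butyldimethylsilyl)oxy]tetradec-9-yn-7-ol
Product: 12 (7R,13R)-1-bromo-7,13-bis[(tert-butyldimethylsilyl)oxy]tetradec-9-yne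
Conditions: TBSCl, imidazole, DMF, rt
Reagents that add atoms: tert-butyldimethylsilyl chloride (TBSCl), CC(C)(C)[Si](C)(C)Cl
Why: Silyl ether formation masks the second hydroxyl so that a Grignard reagent can be made from the bromide.

Step 8
Reactants: 13 3,5-dimethoxybenzaldehyde
Product: 14 2-bromo-3,5-dimethoxybenzaldehyde
Conditions: NBS, MeCN, 0 °C to rt
Reagents that add atoms: N-bromosuccinimide (NBS), O=C1CCC(=O)N1Br
Why: Electrophilic aromatic bromination goes to C2, which is ortho and para to the two methoxy groups and less hindered than C4 between them.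

Step 9
Reactants: 12 (7R,13R)-1-bromo-7,13-bis[(tert-butyldimethylsilyl)oxy]tetradec-9-yne; 14 2-bromo-3,5-dimethoxybenzaldehyde
Product: 16 (1RS,8R,14R)-1-(2-bromo-3,5-dimethoxyphenyl)-8,14-bis[(tert-butyldimethylsilyl)oxy]pentadec-10-yn-1-ol, via Grignard reagent 15 (not isolated)
Conditions: Mg, THF, 40 °C; then 14, THF, −78 to 0 °C; H2O
Reagents that add atoms: none
Why: Grignard formation at the primary bromide and 1,2-addition to the aldehyde, the aryl bromide being inert to an alkylmagnesium halide at low temperature; the unselective new carbinol is erased in step 10.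

Step 10
Reactants: 16 (1RS,8R,14R)-1-(2-bromo-3,5-dimethoxyphenyl)-8,14-bis[(tert-butyldimethylsilyl)oxy]pentadec-10-yn-1-ol
Product: 17 (8R,14R)-1-(2-bromo-3,5-dimethoxyphenyl)-8,14-bis[(tert-butyldimethylsilyl)oxy]pentadec-10-yn-1-one
Conditions: Dess–Martin periodinane, CH2Cl2, rt
Reagents that add atoms: none
Why: Dess–Martin oxidation converts the benzylic alcohol to the aryl ketone under mild conditions that spare the silyl ethers and the alkyne.

Step 11
Reactants: 17 (8R,14R)-1-(2-bromo-3,5-dimethoxyphenyl)-8,14-bis[(tert-butyldimethylsilyl)oxy]pentadec-10-yn-1-one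
Product: 18 (1R,8R,14R)-1-(2-bromo-3,5-dimethoxyphenyl)-8,14-bis[(tert-butyldimethylsilyl)oxy]pentadec-10-yn-1-ol
Conditions: (S)-2-methyl-CBS-oxazaborolidine (20 mol %), catecholborane, toluene, −78 to −40 °C; then H2O
Reagents that add atoms: none
Why: Corey–Bakshi–Shibata reduction with the (S)-oxazaborolidine gives the (R)-carbinol (aryl as the large group, primary alkyl as the small group), and catecholborane at low temperature does not hydroborate the internal alkyne.

Step 12
Reactants: 18 (1R,8R,14R)-1-(2-bromo-3,5-dimethoxyphenyl)-8,14-bis[(tert-butyldimethylsilyl)oxy]pentadec-10-yn-1-ol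
Product: 21 (3R)-3-{(7R,13R)-7,13-bis[(tert-butyldimethylsilyl)oxy]tetradec-9-yn-1-yl}-5,7-dimethoxy-2-benzofuran-1(3H)-one, via dilithio species 19 (not isolated), via hydroxy acid 20 (not isolated)
Conditions: n-BuLi (2.2 equiv), THF, −78 °C; CO2; then 1 M HCl, 0 °C to rt
Reagents that add atoms: carbon dioxide, O=C=O
Why: Bromine–lithium exchange on the lithium alkoxide, carboxylation of the aryllithium and acid-induced lactonisation of the ortho-hydroxyalkyl benzoic acid form the phthalide without breaking the carbinol C–O bond, so C3 stays (R).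

Step 13
Reactants: 21 (3R)-3-{(7R,13R)-7,13-bis[(tert-butyldimethylsilyl)oxy]tetradec-9-yn-1-yl}-5,7-dimethoxy-2-benzofuran-1(3H)-one
Product: 22 (3R)-3-[(7R,13R)-7,13-dihydroxytetradec-9-yn-1-yl]-5,7-dimethoxy-2-benzofuran-1(3H)-one
Conditions: HF·pyridine, pyridine, THF, 0 °C to rt
Reagents that add atoms: none
Why: Fluoride-driven cleavage of both silyl ethers under buffered conditions leaves the lactone, C3 and the alkyne untouched.

Step 14
Reactants: 22 (3R)-3-[(7R,13R)-7,13-dihydroxytetradec-9-yn-1-yl]-5,7-dimethoxy-2-benzofuran-1(3H)-one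
Product: 24 (3R)-5,7-dimethoxy-3-{6-[(2R,5S,7R)-7-methyl-1,6-dioxaspiro[4.4]nonan-2-yl]hexyl}-2-benzofuran-1(3H)-one, via enol ether 23 (not isolated)
Conditions: Ph3PAuMe (2 mol %), (S,S)-IDPi acid (5 mol %), 4 Å MS, toluene, −40 °C; then Et3N
Reagents that add atoms: none
Why: Proposed new method: protonolysis of Ph3PAuMe by the IDPi acid (methane is lost) gives a silver-free cationic monovalent gold catalyst whose only counter-anion is the confined chiral imidodiphosphorimidate, this gold species effects 5-exo-dig anti-oxyauration and protodeauration of the alkyne by the C13' hydroxyl to give (Z)-enol ether 23, and the remaining free IDPi acid protonates 23 at C9' so that the C7' hydroxyl closes onto C10' within the catalyst-bound chiral ion pair, which sets the spiro carbon as (5S) under kinetic catalyst control (the two carbinol centres are pseudo-C2-related and give no thermodynamic bias, roughly 1:1 at equilibrium, and no bond to an existing stereocentre is broken), while the cold Et3N quench prevents acid equilibration; the closest known reaction types are gold-catalysed cycloisomerisation of alkynediols to spiroketals (no control at the spiro carbon) and confined imidodiphosphoric acid catalysed asymmetric spiroacetalisation of preformed hydroxy enol ethers.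

**Compound list**

1 | 1-(trimethylsilyl)propyne | CC#C[Si](C)(C)C | starting material
2 | (R)-propylene oxide, (2R)-2-methyloxirane | C[C@@H]1CO1 | starting material
3 | [3-(trimethylsilyl)prop-2-yn-1-yl]lithium | [Li]CC#C[Si](C)(C)C | intermediate
4 | (2R)-6-(trimethylsilyl)hex-5-yn-2-ol | C[C@@H](O)CCC#C[Si](C)(C)C | intermediate
5 | tert-butyldimethyl{[(2R)-6-(trimethylsilyl)hex-5-yn-2-yl]oxy}silane | C[C@@H](O[Si](C)(C)C(C)(C)C)CCC#C[Si](C)(C)C | intermediate
6 | tert-butyl[(2R)-hex-5-yn-2-yloxy]dimethylsilane | C[C@@H](O[Si](C)(C)C(C)(C)C)CCC#C | intermediate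
7 | 8-bromooct-1-ene | C=CCCCCCCBr | starting material
8 | rac-2-(6-bromohexyl)oxirane | BrCCCCCCC1CO1 | intermediate
9 | (2R)-2-(6-bromohexyl)oxirane | BrCCCCCC[C@@H]1CO1 | intermediate
10 | {(5R)-5-[(tert-butyldimethylsilyl)oxy]hex-1-yn-1-yl}lithium | [Li]C#CCC[C@@H](C)O[Si](C)(C)C(C)(C)C | intermediate
11 | (7R,13R)-1-bromo-13-[(tert-butyldimethylsilyl)oxy]tetradec-9-yn-7-ol | C[C@@H](O[Si](C)(C)C(C)(C)C)CCC#CC[C@H](O)CCCCCCBr | intermediate
12 | (7R,13R)-1-bromo-7,13-bis[(tert-butyldimethylsilyl)oxy]tetradec-9-yne | C[C@@H](O[Si](C)(C)C(C)(C)C)CCC#CC[C@H](O[Si](C)(C)C(C)(C)C)CCCCCCBr | intermediate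
13 | 3,5-dimethoxybenzaldehyde | COc1cc(OC)cc(C=O)c1 | starting material
14 | 2-bromo-3,5-dimethoxybenzaldehyde | COc1cc(OC)c(Br)c(C=O)c1 | intermediate
15 | {(7R,13R)-7,13-bis[(tert-butyldimethylsilyl)oxy]tetradec-9-yn-1-yl}magnesium bromide | Br[Mg]CCCCCC[C@@H](O[Si](C)(C)C(C)(C)C)CC#CCC[C@@H](C)O[Si](C)(C)C(C)(C)C | intermediate
16 | (1RS,8R,14R)-1-(2-bromo-3,5-dimethoxyphenyl)-8,14-bis[(tert-butyldimethylsilyl)oxy]pentadec-10-yn-1-ol | COc1cc(OC)c(Br)c(c1)C(O)CCCCCC[C@@H](O[Si](C)(C)C(C)(C)C)CC#CCC[C@@H](C)O[Si](C)(C)C(C)(C)C | intermediate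
17 | (8R,14R)-1-(2-bromo-3,5-dimethoxyphenyl)-8,14-bis[(tert-butyldimethylsilyl)oxy]pentadec-10-yn-1-one | COc1cc(OC)c(Br)c(c1)C(=O)CCCCCC[C@@H](O[Si](C)(C)C(C)(C)C)CC#CCC[C@@H](C)O[Si](C)(C)C(C)(C)C | intermediate
18 | (1R,8R,14R)-1-(2-bromo-3,5-dimethoxyphenyl)-8,14-bis[(tert-butyldimethylsilyl)oxy]pentadec-10-yn-1-ol | COc1cc(OC)c(Br)c(c1)[C@H](O)CCCCCC[C@@H](O[Si](C)(C)C(C)(C)C)CC#CCC[C@@H](C)O[Si](C)(C)C(C)(C)C | intermediate
19 | aryllithium lithium alkoxide of 18 (Li in place of Br and of the hydroxyl H) | COc1cc(OC)c([Li])c(c1)[C@H](O[Li])CCCCCC[C@@H](O[Si](C)(C)C(C)(C)C)CC#CCC[C@@H](C)O[Si](C)(C)C(C)(C)C | intermediate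
20 | 2-{(1R,8R,14R)-8,14-bis[(tert-butyldimethylsilyl)oxy]-1-hydroxypentadec-10-yn-1-yl}-4,6-dimethoxybenzoic acid | COc1cc(OC)c(C(O)=O)c(c1)[C@H](O)CCCCCC[C@@H](O[Si](C)(C)C(C)(C)C)CC#CCC[C@@H](C)O[Si](C)(C)C(C)(C)C | intermediate
21 | (3R)-3-{(7R,13R)-7,13-bis[(tert-butyldimethylsilyl)oxy]tetradec-9-yn-1-yl}-5,7-dimethoxy-2-benzofuran-1(3H)-one | COc1cc(OC)c2c(c1)[C@@H](CCCCCC[C@@H](O[Si](C)(C)C(C)(C)C)CC#CCC[C@@H](C)O[Si](C)(C)C(C)(C)C)OC2=O | intermediate
22 | (3R)-3-[(7R,13R)-7,13-dihydroxytetradec-9-yn-1-yl]-5,7-dimethoxy-2-benzofuran-1(3H)-one | COc1cc(OC)c2c(c1)[C@@H](CCCCCC[C@@H](O)CC#CCC[C@@H](C)O)OC2=O | intermediate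
23 | (3R)-3-{(7R,9Z)-7-hydroxy-9-[(5R)-5-methyloxolan-2-ylidene]nonyl}-5,7-dimethoxy-2-benzofuran-1(3H)-one | COc1cc(OC)c2c(c1)[C@@H](CCCCCC[C@@H](O)C/C=C3/CC[C@@H](C)O3)OC2=O | intermediate
24 | (3R)-5,7-dimethoxy-3-{6-[(2R,5S,7R)-7-methyl-1,6-dioxaspiro[4.4]nonan-2-yl]hexyl}-2-benzofuran-1(3H)-one | COc1cc(OC)c2c(c1)[C@@H](CCCCCC[C@@H]1CC[C@]3(CC[C@@H](C)O3)O1)OC2=O | target

**Step count and risks**

Total steps: 14. Longest linear sequence: 11 steps (1, 2, 3, 6, 7, 9, 10, 11, 12, 13, 14), from 1-(trimethylsilyl)propyne and (R)-propylene oxide.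

The three steps most likely to fail:

Step 14 (the proposed new step). The gold species rather than the chiral acid may close the second ring and give an unselective background reaction. The catalyst may discriminate poorly between the two spiro epimers. The strong acid may also equilibrate the product before the quench. The fallback uses known chemistry, sets out from diol 22 and comes back to the route at 24. AuCl (5 mol %) in CH2Cl2 at rt, followed by PPTS, gives the thermodynamic, roughly 1:1 mixture of 24 and its spiro epimer (3R)-5,7-dimethoxy-3-{6-[(2R,5R,7R)-7-methyl-1,6-dioxaspiro[4.4]nonan-2-yl]hexyl}-2-benzofuran-1(3H)-one F1. The two diastereomers are separated by preparative HPLC, and the unwanted one is equilibrated again with PPTS in CH2Cl2 and recycled, so the material converges on 24 without any catalyst control.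

Step 11. The ortho-bromo, long-chain aryl ketone may give a modest ee, and the borane may attack the alkyne. The fallback sets out from ketone 17 and comes back to the route at 21, replacing steps 11 and 12. Methoxycarbonylation of the aryl bromide (Pd(OAc)2, Xantphos, CO, MeOH, Et3N, DMF, 80 °C) gives the keto ester methyl 2-{(8R,14R)-8,14-bis[(tert-butyldimethylsilyl)oxy]pentadec-10-ynoyl}-4,6-dimethoxybenzoate F2. Asymmetric transfer hydrogenation with RuCl[(R,R)-TsDPEN](p-cymene) in HCO2H/Et3N at 40 °C, which does not reduce alkynes, gives the hydroxy ester methyl 2-{(1R,8R,14R)-8,14-bis[(tert-butyldimethylsilyl)oxy]-1-hydroxypentadec-10-yn-1-yl}-4,6-dimethoxybenzoate F3. This lactonises in the flask with loss of methanol to phthalide 21.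

Step 12. The hindered aryllithium, flanked by a methoxy group and the lithium alkoxide, may be quenched or alkylated by 1-bromobutane before it is carboxylated. The fallback sets out from bromo alcohol 18 and comes back to the route at 21. Palladium-catalysed carbonylative lactonisation (Pd(OAc)2, Xantphos, CO, Et3N, toluene, 100 °C) proceeds by oxidative addition, CO insertion and intramolecular capture of the acylpalladium by the benzylic hydroxyl, with no organolithium involved. It makes no compound outside the list (none F0).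

Further compounds
F1 | step 14 | (3R)-5,7-dimethoxy-3-{6-[(2R,5R,7R)-7-methyl-1,6-dioxaspiro[4.4]nonan-2-yl]hexyl}-2-benzofuran-1(3H)-one | COc1cc(OC)c2c(c1)[C@@H](CCCCCC[C@@H]1CC[C@@]3(CC[C@@H](C)O3)O1)OC2=O
F2 | step 11 | methyl 2-{(8R,14R)-8,14-bis[(tert-butyldimethylsilyl)oxy]pentadec-10-ynoyl}-4,6-dimethoxybenzoate | COc1cc(OC)c(C(=O)OC)c(c1)C(=O)CCCCCC[C@@H](O[Si](C)(C)C(C)(C)C)CC#CCC[C@@H](C)O[Si](C)(C)C(C)(C)C
F3 | step 11 | methyl 2-{(1R,8R,14R)-8,14-bis[(tert-butyldimethylsilyl)oxy]-1-hydroxypentadec-10-yn-1-yl}-4,6-dimethoxybenzoate | COc1cc(OC)c(C(=O)OC)c(c1)[C@H](O)CCCCCC[C@@H](O[Si](C)(C)C(C)(C)C)CC#CCC[C@@H](C)O[Si](C)(C)C(C)(C)C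
F0 | step 12 | none | none
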